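**Carrying a reading.** A reading of c(target) in mM cannot be carried from one flask to another, since the epsilon run starts from 300 mM of starting material, the gamma run from 150 mM and the eta run from 65.0 mM. I have these flasks and readings:

| flask | starting material | coupling partner | time |
|---|---|---|---|
| epsilon | 300 mM | 900 mM |  |
| beta | 300 mM | 1400 mM |  |
| gamma | 150 mM | 900 mM |  |
| eta | 65.0 mM | 900 mM | 28 min |

- epsilon run (time / min: [target] / mM): 4.0: 78.9; 8.0: 123.0; 12: 150.8; 16: 167.0; 20: 175.1; 24: 183.0; 28: 181.8
- beta run (time / min: [target] / mM): 4.0: 57.6; 8.0: 98.1; 12: 120.3; 16: 146.5; 20: 158.4; 24: 170.6; 28: 178.1
- gamma run (time / min: [target] / mM): 4.0: 37.1; 8.0: 61.2; 12: 72.2; 16: 81.6; 20: 89.2; 24: 88.3; 28: 89.8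

(each reading ± 2 mM)

- Overall: starting material + coupling partner -> target.
- Constant volume, constant temperature.
- Readings of a species count what is bound in complexes too.
- "The second partner" is coupling partner.
- An order is taken over about fifteen percent of the charge, up and down.

- how the opening rate goes with [starting material] round the charge of the epsilon run: the exponent of the rate at two percent of starting material gone to target (one fixed amount of target, the same in the runs compared)
- how the opening rate goes with [coupling partner] round the charge of the epsilon run: the exponent of the rate at two percent of starting material gone to target
- target in the eta run at 28 min, as a share of the starting material charged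

**Two ways.** I divide c(target) by the charge of starting material, which is the limiting reagent here, with 300 mM against 900 mM of coupling partner in the epsilon run. Comparing at one time and one partner charge takes the clock out of the comparison. The epsilon run gives 60.6% at 28 min, and the gamma run, with half the starting material, gives 59.9% at 28 min. They differ by 0.70 percentage points, less than the 1.33% that one gamma reading carries. Two different flasks agree, so I trust the mean, 60.2%: the carried share, target at a stated time per starting material charged, at a stated charge of coupling partner.

**My reckoning.** At 4.0 min the share is 26.3% in the epsilon run and 24.7% in the gamma run, so early as well as late the two stay close, and I put the exponent for starting material near one. The eta run has the 900 mM of coupling partner that the epsilon and gamma runs have, and it is asked at 28 min. So I expect 60.2% of its charge, or 39.1 mM.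

**The forecast.** It gives 1 for starting material (0.8 to 1.2), −0.95 for coupling partner (−1.3 to −0.6), and 59.5% for the eta run (54% to 65%). Its ground is: “Halving the starting material leaves k and the percentage yield (about 60%) unchanged”. My share stands above its 59.5%.

**The flask.** The exponents come to 1.0 for starting material and −0.55 for coupling partner, and the eta run gives 60.9%.

    starting material → intermediate (0.2718 min⁻¹)
    intermediate + coupling partner → target (11.64 M⁻¹ min⁻¹)
    intermediate → side product (0.05814 min⁻¹)
    starting material → decomposed substrate (0.1548 min⁻¹)
    starting material + coupling partner ⇌ idle substrate-reagent adduct, settled at all times (3.080 M⁻¹)

**The difference.** The exponent for coupling partner lies above the forecast's range. At an equal amount of target made, the beta run's rate is 0.73 of the epsilon run's, where the forecast reads about 0.65 from its opening rates. In the eta run, 60.9% of the charge is 39.6 mM of target, beside my 39.1 mM. The beta run, with 1400 mM of coupling partner, lies outside the partner charge at which the share was read; there the share gives 181 mM, and the reading at 28 min is 178.1 mM.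

The numbers in the tables were computed with made-up constants; scatter was added.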